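## The problem

The target is a B-type proanthocyanidin dimer. An upper 5-deoxyflavan-3-ol (robinetinidol; rings A, B, C) is bonded through C4 to C8 of a lower (+)-gallocatechin unit (rings D, E, F). Remark on the chemistry: the descriptors of the structure are read as (2R,3S,4R) in the upper unit and (2R,3S) in the lower one, i.e. 2,3-trans-3,4-cis, robinetinidol-(4β→8)-gallocatechin.

The two lower centres come with gallocatechin, but they are too far from C4 to steer it. The three upper centres therefore have to control one another. The 3,4-cis relation is the hard one: capture of a flavan-4-yl cation by ring D puts the new aryl group trans to the C3 oxygen and can also attack C6.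

Eleven hydroxyl groups, two air- and base-sensitive pyrogallol rings, a C2 centre that epimerises through ring opening when phenols are free, and an acid-labile C4–C8 bond forbid rough acid, base or oxidant on unprotected material.

The enabling feature appears when the O1–C2 bond of ring C is opened. O1 is then a free phenol on ring A, ortho to C4 and bis-homoallylic to a C2=C3 alkene. C4 carries three very different groups: H, ring A with that phenol, and the ortho,ortho′-disubstituted ring D. An oxidant held on O1 can thus be steered by C4 to one alkene face, and the E geometry links C2 to C3.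

## Retrosynthesis

**23 ⇐ 22.** The ten O–benzyl bonds are cut. Benzyl ethers survive organometallic reagents, Lewis acids and peroxide and leave without acid or base. The forward hydrogenolysis must spare the C4–C8 bond and the two benzylic C2–O1 bonds.

**22 ⇐ 21.** The O1–C2 bond is cut, giving the epoxy phenol 21. The neighbouring cut, C4–C8 by cation coupling, gives 3,4-trans and C6/C8 mixtures. The forward step must be a 6-endo opening at benzylic C2 with inversion (2,3-trans), leaving the C3–O bond untouched.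

**21 ⇐ 20.** The C2–O and C3–O bonds of the oxirane are cut, giving the E-alkene 20; two stereocentres disappear. A dihydroxylation would ignore the phenol and would leave a diol to be differentiated. Here the phenol serves twice, as directing group and later as nucleophile. The forward step needs face selectivity from C4.

**20 ⇐ 18.** O1 is masked as a methoxymethyl ether, the usual mask next to an aryl–metal bond. It must come off without Brønsted acid, because the C4–C8 bond of 18 is a vinylogous, acid-labile diarylmethane link.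

**18 ⇐ 12 + 15.** The C4–C4a bond is cut with allylic transposition (anti-SN2′, through Grignard reagent 16 and cuprate 17).
- Making C4–C8 the same way would need a precious, doubly ortho-substituted ring D copper reagent in excess.
- Conjugate-addition routes would leave a carbonyl to be turned into the styrene.
- The chosen cut gives C4 and the E-alkene in one step from a cheap ring A reagent and moves the stereochemical problem to a secondary carbinol.

**12 ⇐ 11 ⇐ 7 + 8.** The ester is cut, then the bond between the carbinol carbon (future C2) and the alkenyl carbon (future C3). A Corey–Bakshi–Shibata reduction of the chalcone would have to tell an aryl from a styryl group, a weak distinction. Addition of an E-alkenylzinc reagent to aldehyde 8 tells H from aryl and uses the commercial aldehyde directly.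

**7 ⇐ 6 ⇐ 4 ⇐ 3 ⇐ 2 ⇐ 1.** C8 of perbenzylated gallocatechin is functionalised by regioselective bromination, formylation (through aryllithium 5) and one-carbon homologation to the alkyne.

**15 ⇐ 14 ⇐ 13.** 4-Bromoresorcinol is benzylated at the hydroxyl remote from bromine and protected at the other.

## Roads not taken

**Alternative 1:** Ring C is cut at O1–C8a and C4a–C4, so ring A arrives last as the aryne A2 and the rest sits in the α-benzyloxy-β-hydroxy ketone A1. With CsF, the C2 alkoxide of A1 would add to A2 at the carbon remote from chlorine, and the aryl anion would close on the ketone to give the 4-hydroxy-4-aryl flavan A3.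
- Merits: the most convergent plan; ring C and two bonds in one step; C2 and C3 come from an acyclic fragment.
- Weak points:
  - The alkoxide of A1 is a β-ketol alkoxide; retro-aldol cleavage and epimerisation at C3 threaten under basic fluoride.
  - The aryl anion sits ortho to chlorine and can expel chloride.
  - C4 is formed as a tertiary carbinol, so the 4-hydrogen must be added later by ionic hydrogenation at a centre where proton loss from C3 and loss of ring D compete.
  - Chlorine must be removed at the end.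
- Comparison: this road is shorter and more convergent, which is a real advantage. The chosen plan sets against it a defined control element for each stereocentre and no epimerisable α-centre.

**Alternative 2:** C3–C4 and O1–C2 are cut. The precursor A4 is a ring A ortho-hydroxybenzhydrol already bonded to C8 of ring D, with an E-2-arylvinyl(diisopropyl)silyl group on O7. A chiral phosphoric acid would dehydrate A4 and the tethered vinylsilane would add across C4 and O1 in a quinone methide [4+2] cycloaddition to give A5. Tamao–Fleming oxidation would then turn C3–Si into C3–OH with retention.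
- Merits: three stereocentres and ring C in one step. The tether can only bridge C3 and ring D on one face, so 3,4-cis is enforced by connectivity. On this point it is stronger than the chosen plan.
- Weak points:
  - O7 of ring D must be told apart from O5 and the other phenols before silylation.
  - Vinylsilanes are poor partners for this electron-poor heterodiene.
  - The catalyst alone must set C4 in a very large substrate.
  - The oxidation of a hindered silyl group must spare four electron-rich rings.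
- Comparison: fewer stereochemical assumptions, but an untested cycloaddition and a selective-protection problem. The chosen plan uses perbenzylated gallocatechin and known reaction types. Against the certainty of the tether it sets the size difference between H and ring D at C4 and a reagent-controlled fallback.

**Alternative 3:** Ring C comes from the cis-dihydrobenzofuran carbinol A6. After sulfonylation, Zn(OAc)2 in acetic acid ionises the benzylic carbon, O1 migrates from C3 to C2 and acetate enters at C3, giving the 3-O-acetate A7.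
- Merits: C2 and C3 are set by two stereospecific inversions. No face selection is needed when ring C forms, and the outcome does not depend on the 6-endo versus 5-exo bias.
- Weak points:
  - The problem is moved, not solved: A6 has three contiguous centres including the less stable cis-2,3 pattern.
  - Ionisation without O1 participation would lose C2.
  - Hot acetic acid meets the acid-labile C4–C8 bond.
  - A deacetylation is added.
- Comparison: A6 is exactly what epoxide 21 gives on 5-exo opening with base, so this chemistry stays available as a safety net for ring closure. As a main line it is longer and harsher than the direct 6-endo opening.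

Key step: step 12

Abbreviations in names: GC8 = (2R,3S)-3,5,7-tris(benzyloxy)-2-[3,4,5-tris(benzyloxy)phenyl]chroman-8-yl (lower unit bonded through C8 of ring D); TBP = 3,4,5-tris(benzyloxy)phenyl.

## Route

Step 1
Reactants: 1 (+)-gallocatechin
Product: 2 (2R,3S)-5,7-bis(benzyloxy)-2-[3,4,5-tris(benzyloxy)phenyl]chroman-3-ol
Conditions: BnBr (5.5 equiv), K2CO3, DMF, 0 °C → rt, argon
Reagents that add atoms: benzyl bromide, BrCc1ccccc1
Why: Williamson etherification of the five phenols; carbonate is too weak a base for the secondary 3-OH, and the mild temperature avoids C2 epimerisation.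

Step 2
Reactants: 2 (2R,3S)-5,7-bis(benzyloxy)-2-[3,4,5-tris(benzyloxy)phenyl]chroman-3-ol
Product: 3 (2R,3S)-3,5,7-tris(benzyloxy)-2-[3,4,5-tris(benzyloxy)phenyl]chromane (hexa-O-benzylgallocatechin)
Conditions: NaH, BnBr, Bu4NI (cat.), DMF, 0 °C → rt
Reagents that add atoms: benzyl bromide, BrCc1ccccc1
Why: Williamson benzylation of the alkoxide; with all phenols capped the ring-opening pathway that epimerises C2 is closed.

Step 3
Reactants: 3 hexa-O-benzylgallocatechin
Product: 4 (2R,3S)-3,5,7-tris(benzyloxy)-8-bromo-2-[3,4,5-tris(benzyloxy)phenyl]chromane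
Conditions: NBS (1.0 equiv), CH2Cl2, −40 °C → rt
Reagents that add atoms: N-bromosuccinimide, O=C1CCC(=O)N1Br
Why: Electrophilic aromatic bromination; in benzylated flavan-3-ols C8 of the phloroglucinol ring (activated by three oxygens) is the most nucleophilic position, ahead of C6 and of the pyrogallol ring.

Step 4
Reactants: 4 8-bromo-hexa-O-benzylgallocatechin
Product: 6 (2R,3S)-3,5,7-tris(benzyloxy)-2-[3,4,5-tris(benzyloxy)phenyl]chromane-8-carbaldehyde, via 8-lithio-hexa-O-benzylgallocatechin 5 (not isolated)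
Conditions: n-BuLi, THF, −78 °C; DMF, −78 → 0 °C; aq NH4Cl
Reagents that add atoms: N,N-dimethylformamide, CN(C)C=O
Why: Bromine–lithium exchange followed by Bouveault formylation; exchange at −78 °C is faster than deprotonation of the benzylic ether positions.

Step 5
Reactants: 6 8-formyl-hexa-O-benzylgallocatechin
Product: 7 (2R,3S)-3,5,7-tris(benzyloxy)-8-ethynyl-2-[3,4,5-tris(benzyloxy)phenyl]chromane
Conditions: dimethyl (1-diazo-2-oxopropyl)phosphonate, K2CO3, MeOH/THF, rt
Reagents that add atoms: dimethyl (1-diazo-2-oxopropyl)phosphonate, COP(=O)(OC)C(=[N+]=[N-])C(C)=O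
Why: Seyferth–Gilbert homologation with the Ohira–Bestmann reagent; the aldehyde has no α-hydrogen and the mild carbonate conditions leave all ethers and both stereocentres alone.

Step 6
Reactants: 7 8-ethynyl-hexa-O-benzylgallocatechin; 8 3,4,5-tris(benzyloxy)benzaldehyde
Product: 11 (1S,2E)-3-(GC8)-1-(TBP)prop-2-en-1-ol, via (E)-alkenyl(dicyclohexyl)borane 9 (not isolated), via (E)-alkenyl(methyl)zinc 10 (not isolated)
Conditions: Cy2BH, toluene, 0 °C → rt; Me2Zn, (−)-MIB (5 mol %), −78 → −10 °C; then 8, 0 °C; pH 7 buffer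
Reagents that add atoms: none
Why: Syn-hydroboration fixes the E geometry, boron-to-zinc transmetalation keeps it, and the amino alcohol-catalysed alkenylzinc addition to the aromatic aldehyde proceeds on the Si face, as for dialkylzinc additions with this ligand, setting the (S)-carbinol.

Step 7
Reactants: 11 (1S,2E)-allylic alcohol
Product: 12 (1S,2E)-3-(GC8)-1-(TBP)prop-2-en-1-yl pyridine-2-carboxylate
Conditions: picolinic acid, DCC, DMAP (cat.), CH2Cl2, 0 °C; filtration through Et3N-deactivated silica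
Reagents that add atoms: picolinic acid, OC(=O)c1ccccn1
Why: Steglich esterification under neutral conditions, which avoids ionisation of the doubly activated allylic carbinol; the stereocentre is not touched.

Step 8
Reactants: 13 4-bromoresorcinol
Product: 14 5-(benzyloxy)-2-bromophenol
Conditions: BnBr (1.0 equiv), K2CO3, acetone, reflux; chromatography
Reagents that add atoms: benzyl bromide, BrCc1ccccc1
Why: Williamson mono-etherification; the hydroxyl flanked by bromine is hindered and its phenoxide the less nucleophilic, so the remote hydroxyl should react first, and bis-ether and regioisomer are removed by chromatography.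

Step 9
Reactants: 14 5-(benzyloxy)-2-bromophenol
Product: 15 4-(benzyloxy)-1-bromo-2-(methoxymethoxy)benzene
Conditions: MeOCH2Cl, i-Pr2NEt, CH2Cl2, 0 °C → rt
Reagents that add atoms: chloromethyl methyl ether, COCCl
Why: Standard acetal protection of the phenol; the methoxymethyl ether is stable next to an aryl–magnesium bond and orthogonal to benzyl.

Step 10
Reactants: 12 (1S,2E)-picolinate; 15 4-(benzyloxy)-1-bromo-2-(methoxymethoxy)benzene
Product: 18 (2R,3S)-3,5,7-tris(benzyloxy)-8-{(1R,2E)-1-[4-(benzyloxy)-2-(methoxymethoxy)phenyl]-3-(TBP)prop-2-en-1-yl}-2-(TBP)chromane, via arylmagnesium bromide 16 (not isolated), via bromomagnesium diarylcuprate 17 (not isolated)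
Conditions: 15 (3 equiv), Mg, THF, 40 °C; CuBr·SMe2 (1.5 equiv), −30 °C; then 12, −30 → 0 °C
Reagents that add atoms: none
Why: Copper-mediated anti-SN2′ allylic arylation of a picolinate: magnesium chelation by the picolinate activates the leaving group and the cuprate attacks the ring D-bearing carbon anti to the C–O bond in the rotamer whose carbinol C–H eclipses the alkene, so the (S)-carbinol is transferred into (R)-C4 and the new alkene is E and conjugated with ring B.

Step 11
Reactants: 18 methoxymethyl ether of the triarylpropene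
Product: 20 (2R,3S)-3,5,7-tris(benzyloxy)-8-{(1R,2E)-1-[4-(benzyloxy)-2-hydroxyphenyl]-3-(TBP)prop-2-en-1-yl}-2-(TBP)chromane, via aryl trimethylsilyl ether 19 (not isolated)
Conditions: Me3SiOTf, 2,2′-bipyridyl, CH2Cl2, 0 °C → rt; then H2O
Reagents that add atoms: none
Why: Silyl triflate/bipyridyl cleavage of an aryl methoxymethyl ether through the aryl silyl ether, which water hydrolyses; the non-protic conditions spare the acid-labile C4–C8 bond, the styrene and the benzyl ethers.

Step 12
Reactants: 20 (1R,2E)-triarylpropene with free ring A phenol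
Product: 21 (2R,3S)-3,5,7-tris(benzyloxy)-8-{(R)-[4-(benzyloxy)-2-hydroxyphenyl][(2S,3S)-3-(TBP)oxiran-2-yl]methyl}-2-(TBP)chromane
Conditions: VO(acac)2 (10 mol %), t-BuOOH (1.5 equiv, in decane), 4 Å MS, toluene, 0 °C → rt; aq Na2S2O3; Et3N-deactivated silica
Reagents that add atoms: tert-butyl hydroperoxide, CC(C)(C)OO
Why: VO(acac)2 is oxidised by t-BuOOH to a pentavalent oxovanadium species that takes up the ring A phenoxide of 20 and a tert-butylperoxide ligand and passes the peroxide oxygen to the C2=C3 alkene within this complex; the closest known reaction type is the hydroxyl-directed vanadium epoxidation of allylic to bis-homoallylic alcohols and, on this substrate class, of ortho-(alk-2-enyl)phenols. The oxirane is closed by concerted syn transfer of one oxygen atom to both alkene carbons (a [2+1] addition, not a stepwise ring closure), so the E geometry is carried stereospecifically into a trans-oxirane, which fixes C2 relative to C3. The face is decided by C4: in the reactive rotamer the C4–H bond lies in the alkene plane on the C2 side (least allylic strain, and the ortho,ortho′-disubstituted ring D cannot take that place), which puts ring A above and ring D below the plane. Because the oxidant is tied to the ring A phenoxide it can reach the alkene only from the ring A face, which for (R)-C4 gives the (2S,3S)-oxirane, the one whose C3–O bond lies cis to ring D once ring C is closed. The step needs π-face selectivity and chemoselectivity (epoxidation ahead of phenol oxidation and of epoxide opening); the first rests on the tether and on the size difference between H and ring D at C4, the second on the rate gain of intramolecular delivery, the low temperature and the absence of added acid. Should part of 21 open in the flask under the Lewis-acidic vanadium, the expected product is 22, the product of the next step, so this is not a loss.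

Step 13
Reactants: 21 (2S,3S)-epoxy phenol
Product: 22 (2R,3S,4R)-7-(benzyloxy)-4-(GC8)-2-(TBP)chroman-3-ol
Conditions: (+)-camphorsulfonic acid (10 mol %), CH2Cl2, −20 → 0 °C
Reagents that add atoms: none
Why: Acid-catalysed intramolecular epoxide opening; the 6-endo attack of the phenol at benzylic C2 is favoured electronically over 5-exo attack at C3 and proceeds with inversion, giving 2R (2,3-trans), while the untouched C3–O bond becomes the 3S hydroxyl cis to ring D.

Step 14
Reactants: 22 deca-O-benzyl dimer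
Product: 23 (2R,3S,4R)-2-(3,4,5-trihydroxyphenyl)-4-[(2R,3S)-3,5,7-trihydroxy-2-(3,4,5-trihydroxyphenyl)chroman-8-yl]chromane-3,7-diol (target)
Conditions: H2 (1 atm), Pd(OH)2/C, THF/MeOH/H2O, rt; filtration and freeze-drying under argon
Reagents that add atoms: none
Why: Hydrogenolysis of the ten benzyl ethers, the standard last step for benzylated proanthocyanidins; at ambient pressure the C4–C8 bond and the ring C and ring F C2–O1 bonds are kept and no stereocentre is affected.

## Compound list

1 | (+)-gallocatechin, (2R,3S)-2-(3,4,5-trihydroxyphenyl)chromane-3,5,7-triol | Oc1cc(O)c2c(c1)O[C@H](c1cc(O)c(O)c(O)c1)[C@@H](O)C2 | starting material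

2 | (2R,3S)-5,7-bis(benzyloxy)-2-[3,4,5-tris(benzyloxy)phenyl]chroman-3-ol | C(c1ccccc1)Oc1cc(OCc2ccccc2)c2c(c1)O[C@H](c1cc(OCc3ccccc3)c(OCc3ccccc3)c(OCc3ccccc3)c1)[C@@H](O)C2 | intermediate

3 | (2R,3S)-3,5,7-tris(benzyloxy)-2-[3,4,5-tris(benzyloxy)phenyl]chromane | C(c1ccccc1)Oc1cc(OCc2ccccc2)c2c(c1)O[C@H](c1cc(OCc3ccccc3)c(OCc3ccccc3)c(OCc3ccccc3)c1)[C@@H](OCc1ccccc1)C2 | intermediate

4 | (2R,3S)-3,5,7-tris(benzyloxy)-8-bromo-2-[3,4,5-tris(benzyloxy)phenyl]chromane | Brc1c(OCc2ccccc2)cc(OCc2ccccc2)c2c1O[C@H](c1cc(OCc3ccccc3)c(OCc3ccccc3)c(OCc3ccccc3)c1)[C@@H](OCc1ccccc1)C2 | intermediate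

5 | [(2R,3S)-3,5,7-tris(benzyloxy)-2-(3,4,5-tris(benzyloxy)phenyl)chroman-8-yl]lithium | [Li]c1c(OCc2ccccc2)cc(OCc2ccccc2)c2c1O[C@H](c1cc(OCc3ccccc3)c(OCc3ccccc3)c(OCc3ccccc3)c1)[C@@H](OCc1ccccc1)C2 | intermediate (not isolated)

6 | (2R,3S)-3,5,7-tris(benzyloxy)-2-[3,4,5-tris(benzyloxy)phenyl]chromane-8-carbaldehyde | O=Cc1c(OCc2ccccc2)cc(OCc2ccccc2)c2c1O[C@H](c1cc(OCc3ccccc3)c(OCc3ccccc3)c(OCc3ccccc3)c1)[C@@H](OCc1ccccc1)C2 | intermediate

7 | (2R,3S)-3,5,7-tris(benzyloxy)-8-ethynyl-2-[3,4,5-tris(benzyloxy)phenyl]chromane | C#Cc1c(OCc2ccccc2)cc(OCc2ccccc2)c2c1O[C@H](c1cc(OCc3ccccc3)c(OCc3ccccc3)c(OCc3ccccc3)c1)[C@@H](OCc1ccccc1)C2 | intermediate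

8 | 3,4,5-tris(benzyloxy)benzaldehyde | O=Cc1cc(OCc2ccccc2)c(OCc2ccccc2)c(OCc2ccccc2)c1 | starting material

9 | dicyclohexyl[(E)-2-(GC8)ethenyl]borane | C1CCCCC1B(C1CCCCC1)/C=C/c1c(OCc2ccccc2)cc(OCc2ccccc2)c2c1O[C@H](c1cc(OCc3ccccc3)c(OCc3ccccc3)c(OCc3ccccc3)c1)[C@@H](OCc1ccccc1)C2 | intermediate (not isolated)

10 | methyl[(E)-2-(GC8)ethenyl]zinc | C[Zn]/C=C/c1c(OCc2ccccc2)cc(OCc2ccccc2)c2c1O[C@H](c1cc(OCc3ccccc3)c(OCc3ccccc3)c(OCc3ccccc3)c1)[C@@H](OCc1ccccc1)C2 | intermediate (not isolated)

11 | (1S,2E)-3-(GC8)-1-[3,4,5-tris(benzyloxy)phenyl]prop-2-en-1-ol | O[C@@H](/C=C/c1c(OCc2ccccc2)cc(OCc2ccccc2)c2c1O[C@H](c1cc(OCc3ccccc3)c(OCc3ccccc3)c(OCc3ccccc3)c1)[C@@H](OCc1ccccc1)C2)c1cc(OCc2ccccc2)c(OCc2ccccc2)c(OCc2ccccc2)c1 | intermediate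

12 | (1S,2E)-3-(GC8)-1-[3,4,5-tris(benzyloxy)phenyl]prop-2-en-1-yl pyridine-2-carboxylate | O=C(c1ccccn1)O[C@@H](/C=C/c1c(OCc2ccccc2)cc(OCc2ccccc2)c2c1O[C@H](c1cc(OCc3ccccc3)c(OCc3ccccc3)c(OCc3ccccc3)c1)[C@@H](OCc1ccccc1)C2)c1cc(OCc2ccccc2)c(OCc2ccccc2)c(OCc2ccccc2)c1 | intermediate

13 | 4-bromoresorcinol | Oc1ccc(Br)c(O)c1 | starting material

14 | 5-(benzyloxy)-2-bromophenol | Oc1cc(OCc2ccccc2)ccc1Br | intermediate

15 | 4-(benzyloxy)-1-bromo-2-(methoxymethoxy)benzene | COCOc1cc(OCc2ccccc2)ccc1Br | intermediate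

16 | [4-(benzyloxy)-2-(methoxymethoxy)phenyl]magnesium bromide | COCOc1cc(OCc2ccccc2)ccc1[Mg]Br | intermediate (not isolated)

17 | bromomagnesium bis[4-(benzyloxy)-2-(methoxymethoxy)phenyl]cuprate | COCOc1cc(OCc2ccccc2)ccc1[Cu-]c1ccc(OCc2ccccc2)cc1OCOC.[Mg+]Br | intermediate (not isolated)

18 | (2R,3S)-3,5,7-tris(benzyloxy)-8-{(1R,2E)-1-[4-(benzyloxy)-2-(methoxymethoxy)phenyl]-3-[3,4,5-tris(benzyloxy)phenyl]prop-2-en-1-yl}-2-[3,4,5-tris(benzyloxy)phenyl]chromane | COCOc1cc(OCc2ccccc2)ccc1[C@@H](/C=C/c1cc(OCc2ccccc2)c(OCc2ccccc2)c(OCc2ccccc2)c1)c1c(OCc2ccccc2)cc(OCc2ccccc2)c2c1O[C@H](c1cc(OCc3ccccc3)c(OCc3ccccc3)c(OCc3ccccc3)c1)[C@@H](OCc1ccccc1)C2 | intermediate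

19 | trimethylsilyl ether of 20 at the ring A phenol | C[Si](C)(C)Oc1cc(OCc2ccccc2)ccc1[C@@H](/C=C/c1cc(OCc2ccccc2)c(OCc2ccccc2)c(OCc2ccccc2)c1)c1c(OCc2ccccc2)cc(OCc2ccccc2)c2c1O[C@H](c1cc(OCc3ccccc3)c(OCc3ccccc3)c(OCc3ccccc3)c1)[C@@H](OCc1ccccc1)C2 | intermediate (not isolated)

20 | (2R,3S)-3,5,7-tris(benzyloxy)-8-{(1R,2E)-1-[4-(benzyloxy)-2-hydroxyphenyl]-3-[3,4,5-tris(benzyloxy)phenyl]prop-2-en-1-yl}-2-[3,4,5-tris(benzyloxy)phenyl]chromane | Oc1cc(OCc2ccccc2)ccc1[C@@H](/C=C/c1cc(OCc2ccccc2)c(OCc2ccccc2)c(OCc2ccccc2)c1)c1c(OCc2ccccc2)cc(OCc2ccccc2)c2c1O[C@H](c1cc(OCc3ccccc3)c(OCc3ccccc3)c(OCc3ccccc3)c1)[C@@H](OCc1ccccc1)C2 | intermediate (precursor of the key step)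

21 | (2R,3S)-3,5,7-tris(benzyloxy)-8-{(R)-[4-(benzyloxy)-2-hydroxyphenyl][(2S,3S)-3-(3,4,5-tris(benzyloxy)phenyl)oxiran-2-yl]methyl}-2-[3,4,5-tris(benzyloxy)phenyl]chromane | Oc1cc(OCc2ccccc2)ccc1[C@H](c1c(OCc2ccccc2)cc(OCc2ccccc2)c2c1O[C@H](c1cc(OCc3ccccc3)c(OCc3ccccc3)c(OCc3ccccc3)c1)[C@@H](OCc1ccccc1)C2)[C@@H]1O[C@H]1c1cc(OCc2ccccc2)c(OCc2ccccc2)c(OCc2ccccc2)c1 | intermediate (product of the key step)

22 | (2R,3S,4R)-7-(benzyloxy)-4-[(2R,3S)-3,5,7-tris(benzyloxy)-2-(3,4,5-tris(benzyloxy)phenyl)chroman-8-yl]-2-[3,4,5-tris(benzyloxy)phenyl]chroman-3-ol | C(c1ccccc1)Oc1ccc2c(c1)O[C@H](c1cc(OCc3ccccc3)c(OCc3ccccc3)c(OCc3ccccc3)c1)[C@@H](O)[C@H]2c1c(OCc2ccccc2)cc(OCc2ccccc2)c2c1O[C@H](c1cc(OCc3ccccc3)c(OCc3ccccc3)c(OCc3ccccc3)c1)[C@@H](OCc1ccccc1)C2 | intermediate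

23 | robinetinidol-(4β→8)-gallocatechin, (2R,3S,4R)-2-(3,4,5-trihydroxyphenyl)-4-[(2R,3S)-3,5,7-trihydroxy-2-(3,4,5-trihydroxyphenyl)chroman-8-yl]chromane-3,7-diol | Oc1ccc2c(c1)O[C@H](c1cc(O)c(O)c(O)c1)[C@@H](O)[C@H]2c1c(O)cc(O)c2c1O[C@H](c1cc(O)c(O)c(O)c1)[C@@H](O)C2 | target

## Step count and risks

Total: 14 steps. Longest linear sequence: 12 steps (steps 1–7 and 10–14 from 1); steps 8 and 9 form the two-step side branch to 15.

**Step 12 (key step).** The most likely failure is poor facial selectivity, because the allylic-strain bias of an E-alkene is modest and rests largely on the bulk of ring D. Competing oxidation of the electron-rich phenol by the vanadium peroxide is the second concern.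

Fallback (reagent control without direction), from 20 back to 21:
- 20 is silylated (t-BuMe2SiCl, imidazole) to the tert-butyldimethylsilyl ether F1.
- F1 is epoxidised by Shi epoxidation with the L-fructose-derived ketone (KHSO5 as Oxone, K2CO3 buffer, MeCN/dimethoxymethane/water, 0 °C). The D-fructose-derived ketone gives (R,R)-oxiranes from trans-β-alkylstyrenes, so its antipode should give the (2S,3S)-oxirane silyl ether F2.
- Bu4NF buffered with acetic acid then frees the phenol and returns to 21.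

**Step 10.** The picolinate may ionise to a 1,3-diarylallyl cation stabilised by ring D, which would erode chirality transfer and regiocontrol. Attack at a carbon flanked by two ortho-substituted rings may also be slow.

Fallback (directed syn displacement on a poorer, non-chelating nucleofuge), from 7 and 8 back to 18:
- The alkenylzinc addition of step 6 is run with (+)-MIB to give the (1R,2E)-allylic alcohol F3.
- F3 is esterified with 2-(diphenylphosphanyl)benzoic acid (DCC, DMAP) to the ortho-(diphenylphosphanyl)benzoate F4.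
- CuBr·SMe2 and slow addition of Grignard reagent 16 in Et2O deliver the aryl group syn to the leaving group through phosphine-bound copper. From the (R)-ester this gives the same (R)-C4 and E-alkene, i.e. 18.

**Step 6.** Hydroboration or transmetalation of the hindered, electron-rich arylalkyne may be sluggish, and uncatalysed background addition would lower the enantioselectivity.

Fallback (alkynyl instead of alkenyl nucleophile, geometry set afterwards), from 7 and 8 back to 11:
- Zinc alkynylide addition of 7 to 8 (Me2Zn, ProPhenol ligand of the antipode that gives the R product) yields the (R)-propargylic alcohol F5.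
- trans-Hydroalumination with NaAlH2(OCH2CH2OMe)2 (Red-Al) in THF at 0 °C and protonation give 11.

**Step 13.** Regiocontrol may be lost (5-exo attack at C3) or C2 may be scrambled through an open benzylic cation, since the twisted para-oxygen of ring B is only a moderate donor. Acid cleavage of the C4–C8 bond is a lesser concern.

Fallback (deliberate 5-exo closure, then ring expansion), from 21 back to 22:
- K2CO3 in MeOH closes 21 by phenoxide attack at C3 with inversion to the cis-dihydrobenzofuran carbinol F6.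
- MsCl/Et3N gives the mesylate F7.
- Zn(OAc)2 in acetic acid moves O1 from C3 to C2 (inversion at C2) while acetate enters at C3 (second inversion there), giving the 3-O-acetate F8.
- K2CO3 in MeOH removes the acetate and returns to 22.

## Further compounds

F1 | step 12 | tert-butyldimethylsilyl ether of 20 at the ring A phenol, (1R,2E) | CC(C)(C)[Si](C)(C)Oc1cc(OCc2ccccc2)ccc1[C@@H](/C=C/c1cc(OCc2ccccc2)c(OCc2ccccc2)c(OCc2ccccc2)c1)c1c(OCc2ccccc2)cc(OCc2ccccc2)c2c1O[C@H](c1cc(OCc3ccccc3)c(OCc3ccccc3)c(OCc3ccccc3)c1)[C@@H](OCc1ccccc1)C2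

F2 | step 12 | tert-butyldimethylsilyl ether of 21 at the ring A phenol, (2S,3S)-oxirane | CC(C)(C)[Si](C)(C)Oc1cc(OCc2ccccc2)ccc1[C@H](c1c(OCc2ccccc2)cc(OCc2ccccc2)c2c1O[C@H](c1cc(OCc3ccccc3)c(OCc3ccccc3)c(OCc3ccccc3)c1)[C@@H](OCc1ccccc1)C2)[C@@H]1O[C@H]1c1cc(OCc2ccccc2)c(OCc2ccccc2)c(OCc2ccccc2)c1

F3 | step 10 | (1R,2E)-3-(GC8)-1-[3,4,5-tris(benzyloxy)phenyl]prop-2-en-1-ol | O[C@H](/C=C/c1c(OCc2ccccc2)cc(OCc2ccccc2)c2c1O[C@H](c1cc(OCc3ccccc3)c(OCc3ccccc3)c(OCc3ccccc3)c1)[C@@H](OCc1ccccc1)C2)c1cc(OCc2ccccc2)c(OCc2ccccc2)c(OCc2ccccc2)c1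

F4 | step 10 | (1R,2E)-3-(GC8)-1-[3,4,5-tris(benzyloxy)phenyl]prop-2-en-1-yl 2-(diphenylphosphanyl)benzoate | O=C(O[C@H](/C=C/c1c(OCc2ccccc2)cc(OCc2ccccc2)c2c1O[C@H](c1cc(OCc3ccccc3)c(OCc3ccccc3)c(OCc3ccccc3)c1)[C@@H](OCc1ccccc1)C2)c1cc(OCc2ccccc2)c(OCc2ccccc2)c(OCc2ccccc2)c1)c1ccccc1P(c1ccccc1)c1ccccc1

F5 | step 6 | (1R)-3-(GC8)-1-[3,4,5-tris(benzyloxy)phenyl]prop-2-yn-1-ol | O[C@@H](C#Cc1c(OCc2ccccc2)cc(OCc2ccccc2)c2c1O[C@H](c1cc(OCc3ccccc3)c(OCc3ccccc3)c(OCc3ccccc3)c1)[C@@H](OCc1ccccc1)C2)c1cc(OCc2ccccc2)c(OCc2ccccc2)c(OCc2ccccc2)c1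

F6 | step 13 | (S)-[(2R,3R)-6-(benzyloxy)-3-(GC8)-2,3-dihydro-1-benzofuran-2-yl][3,4,5-tris(benzyloxy)phenyl]methanol | C(c1ccccc1)Oc1ccc2c(c1)O[C@@H]([C@@H](O)c1cc(OCc3ccccc3)c(OCc3ccccc3)c(OCc3ccccc3)c1)[C@H]2c1c(OCc2ccccc2)cc(OCc2ccccc2)c2c1O[C@H](c1cc(OCc3ccccc3)c(OCc3ccccc3)c(OCc3ccccc3)c1)[C@@H](OCc1ccccc1)C2

F7 | step 13 | methanesulfonate of F6 at the benzylic carbinol, (S) | C(c1ccccc1)Oc1ccc2c(c1)O[C@@H]([C@@H](OS(C)(=O)=O)c1cc(OCc3ccccc3)c(OCc3ccccc3)c(OCc3ccccc3)c1)[C@H]2c1c(OCc2ccccc2)cc(OCc2ccccc2)c2c1O[C@H](c1cc(OCc3ccccc3)c(OCc3ccccc3)c(OCc3ccccc3)c1)[C@@H](OCc1ccccc1)C2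

F8 | step 13 | (2R,3S,4R)-7-(benzyloxy)-4-(GC8)-2-[3,4,5-tris(benzyloxy)phenyl]chroman-3-yl acetate | C(c1ccccc1)Oc1ccc2c(c1)O[C@H](c1cc(OCc3ccccc3)c(OCc3ccccc3)c(OCc3ccccc3)c1)[C@@H](OC(C)=O)[C@H]2c1c(OCc2ccccc2)cc(OCc2ccccc2)c2c1O[C@H](c1cc(OCc3ccccc3)c(OCc3ccccc3)c(OCc3ccccc3)c1)[C@@H](OCc1ccccc1)C2

A1 | alternative 1 | (2R,3R)-2-(benzyloxy)-3-hydroxy-1-(GC8)-3-[3,4,5-tris(benzyloxy)phenyl]propan-1-one | O[C@H](c1cc(OCc2ccccc2)c(OCc2ccccc2)c(OCc2ccccc2)c1)[C@@H](OCc1ccccc1)C(=O)c1c(OCc2ccccc2)cc(OCc2ccccc2)c2c1O[C@H](c1cc(OCc3ccccc3)c(OCc3ccccc3)c(OCc3ccccc3)c1)[C@@H](OCc1ccccc1)C2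

A2 | alternative 1 | 5-(benzyloxy)-3-chlorobenzyne | ClC1=CC(OCc2ccccc2)=CC#C1

A3 | alternative 1 | 3,7-bis(benzyloxy)-5-chloro-4-(GC8)-2-[3,4,5-tris(benzyloxy)phenyl]chroman-4-ol, C2 and C3 arranged in space as in 22, either C4 epimer | C(c1ccccc1)Oc1cc(Cl)c2c(c1)O[C@H](c1cc(OCc3ccccc3)c(OCc3ccccc3)c(OCc3ccccc3)c1)[C@@H](OCc1ccccc1)C2(O)c1c(OCc2ccccc2)cc(OCc2ccccc2)c2c1O[C@H](c1cc(OCc3ccccc3)c(OCc3ccccc3)c(OCc3ccccc3)c1)[C@@H](OCc1ccccc1)C2

A4 | alternative 2 | [4-(benzyloxy)-2-hydroxyphenyl]{(2R,3S)-3,5-bis(benzyloxy)-7-[diisopropyl((E)-2-(3,4,5-tris(benzyloxy)phenyl)ethenyl)silyloxy]-2-[3,4,5-tris(benzyloxy)phenyl]chroman-8-yl}methanol, either carbinol epimer | Oc1cc(OCc2ccccc2)ccc1C(O)c1c(O[Si](C(C)C)(C(C)C)/C=C/c2cc(OCc3ccccc3)c(OCc3ccccc3)c(OCc3ccccc3)c2)cc(OCc2ccccc2)c2c1O[C@H](c1cc(OCc3ccccc3)c(OCc3ccccc3)c(OCc3ccccc3)c1)[C@@H](OCc1ccccc1)C2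

A5 | alternative 2 | 3-silyl flavan with a cis-fused diisopropyl-oxasilinane ring bridging C3 and O7 of ring D, C2, C3 and C4 arranged as in 22 | c9ccccc9COc1ccc2c(c1)O[C@H](c5cc(OCc9ccccc9)c(OCc9ccccc9)c(OCc9ccccc9)c5)[C@@H]7[C@H]2c3c(O[Si]7(C(C)C)C(C)C)cc(OCc9ccccc9)c4c3O[C@H](c6cc(OCc9ccccc9)c(OCc9ccccc9)c(OCc9ccccc9)c6)[C@@H](OCc9ccccc9)C4

A6 | alternative 3 | (S)-[(2R,3R)-6-(benzyloxy)-3-(GC8)-2,3-dihydro-1-benzofuran-2-yl][3,4,5-tris(benzyloxy)phenyl]methanol (same structure as F6) | C(c1ccccc1)Oc1ccc2c(c1)O[C@@H]([C@@H](O)c1cc(OCc3ccccc3)c(OCc3ccccc3)c(OCc3ccccc3)c1)[C@H]2c1c(OCc2ccccc2)cc(OCc2ccccc2)c2c1O[C@H](c1cc(OCc3ccccc3)c(OCc3ccccc3)c(OCc3ccccc3)c1)[C@@H](OCc1ccccc1)C2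

A7 | alternative 3 | (2R,3S,4R)-7-(benzyloxy)-4-(GC8)-2-[3,4,5-tris(benzyloxy)phenyl]chroman-3-yl acetate (same structure as F8) | C(c1ccccc1)Oc1ccc2c(c1)O[C@H](c1cc(OCc3ccccc3)c(OCc3ccccc3)c(OCc3ccccc3)c1)[C@@H](OC(C)=O)[C@H]2c1c(OCc2ccccc2)cc(OCc2ccccc2)c2c1O[C@H](c1cc(OCc3ccccc3)c(OCc3ccccc3)c(OCc3ccccc3)c1)[C@@H](OCc1ccccc1)C2
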